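- The pitfall is to take the hottest flask for the best because it is the quickest: both steps here give back on heating, and E also drains into D.

| setting | north-east | north-west | north |
|---|---|---|---|
| Z | 0.020 M | 0.020 M | 0.020 M |
| temperature | 50 °C | 25 °C | 75 °C |
| time | 12 h | 12 h | 12 h |

    E ⇌ D (K1 = 0.87, k1 = 0.0012 min⁻¹, Ea1 = 119 kJ mol⁻¹, ΔH1 = −34.0 kJ mol⁻¹)
    Z ⇌ E + X (K2 = 0.0019 M, k2 = 0.017 min⁻¹, Ea2 = 94.0 kJ mol⁻¹, ΔH2 = −34.0 kJ mol⁻¹)
    (constants at 50 °C)

- the flask that comes out highest in amount of E, in percent of the Z charged, or "all alike" when all lie within 1.5 percentage points (north-east / north-west / north / all alike)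
- E at the end, in percent of the Z charged, north-east
- E at the end, in percent of the Z charged, north-west
- E at the end, in percent of the Z charged, north

- at 50 °C the constants are as listed, elsewhere as the activation energies and enthalpies make them

- Call Kz the constant of Z ⇌ E + X and Kd the constant of E ⇌ D. In north, Kz is 7.66 × 10⁻⁴ M, and since both enthalpies are −34.0 kJ mol⁻¹, Kd falls by the same factor to 0.351.
- North has time for both steps: Z has a forward half-life of 3.31 min, and E and D relax with a half-life of 0.104 h. I therefore expect thermodynamic control there.
- Each Z lost gives one X and one E or D, so [X] = [E] × (one plus Kd). Kz then turns into the pool constant P = Kz × (one plus Kd), 0.00103 M in north, and [X] is the square root of P × (charge minus [X]).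
- I iterate for north. With no Z spent, [X] is 0.00455 M; put back, that gives 0.00400 M, and once more 0.00407 M. So E is 15.1% of the charge.
- North-east has 2.68 half-lives of E and D, so it is unfinished. It lies between 18.3%, with the full P, and 26.4%, with Kz in place of P, and I put it nearer the lower figure.
- In north-west, the forward constant of E ⇌ D times the run is 2.11%, the share lost by E present from the start, and E formed later has less time, so I let Kz stand in for P, which gives [X] = 0.00809 M, a ceiling of 40.4%. Near that ceiling the relaxation half-life is 3.24 h, so 12 h reaches 37.3%, before counting the drain to D. That is more than the other flasks, so I commit to north-west.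
- The forecast gives 20% for north-east, 35.3% for north-west and 15% for north, with north-west highest, since “it still ends clearly highest”.
- The simulation gives 20.1% for north-east, 35.3% for north-west and 15.0% for north, with north-west highest.
- The neighbour flask is north with 0.0050 M of Z, a quarter of the charge, at the same temperature, so P stays 0.00103 M. The first [X] is 0.00227 M, then 0.00168 M, then 0.00185 M, which puts E at 27.4% of its charge. The flask reads 26.9%, with [X] at 0.00182 M.

All constants are those of an exercise; no experiment stands behind them.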